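The runs were computed with constants of no real substance; noise was put on by code.

If I take the main step by itself, starting material splits into target and side product at a fixed ratio, and the share of target in the two stays flat. I built the flask up from there.

| setting | south | south-west | east | flask |
|---|---|---|---|---|
| starting material | 0.13 M | 0.30 M | 0.20 M | 0.20 M |
| protic impurity | 0.010 M | 0.010 M | 0.015 M | 0.0100 M |
| remark | run made earlier | run made earlier | run made earlier |  |
| time |  |  |  | 5.0 h |

| run | time / h | target / % | side product / % |
|---|---|---|---|
| south | 0.500 | 13.2 | 63.3 |
| south | 1.00 | 14.4 | 70.6 |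
| south | 2.50 | 14.9 | 75.6 |
| south | 6.00 | 14.6 | 76.4 |
| south-west | 0.500 | 13.8 | 66.2 |
| south-west | 1.00 | 15.8 | 74.1 |
| south-west | 2.50 | 16.0 | 78.1 |
| south-west | 6.00 | 15.8 | 80.3 |
| east | 1.50 | 14.7 | 72.6 |
| east | 3.00 | 15.1 | 75.9 |
| east | 5.00 | 14.9 | 76.6 |
| east | 6.00 | 14.4 | 76.3 |

(scatter of a reading: 0.5 percentage points)

* share of target in target plus side product at 4.0 min
* share of target in target plus side product at 30 min
* share of target in target plus side product at 5.0 h

- what was read earlier has a scatter of 0.5 percentage points, one standard deviation

1. Main step. At 0.500 h the south run read a share of 17.3% and the south-west run 17.2%, though their charges differ. I took the mean, 17.3%, as the branch share, the selectivity of the split.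

2. Protic impurity. In the flask it amounts to 5.00% of the charge. I assumed it removes starting material before the split. So I left the share unchanged and expected target plus side product to level off near 95.0% of the charge.

3. Slow loss. By 6.00 h the mean share of the 3 runs had sunk to 16.1%. That is a fractional fall of 0.0123 h⁻¹, the fade. It is a reading and carries the scatter.

4. Reckoning. Running the fade from 0.500 h, I got 17.4% at 4.0 min, 17.3% at 30 min and 16.3% at 5.0 h.

5. Forecast. It gave 17.4%, 17.2% and 16.3%, reading the fall as “suggesting slow loss of target, possibly to side product”. My figure at 30 min differs from it in the last digit; my other two figures print the same as its figures.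

The flask gave 17.6%, 17.5% and 16.3%.

    starting material → intermediate A (k = 0.280 min⁻¹)
    intermediate A ⇌ intermediate B (K = 3.10, k = 0.0670 min⁻¹)
    starting material ⇌ intermediate C (K = 0.750, k = 0.100 min⁻¹)
    intermediate A → intermediate D (k = 0.320 min⁻¹)
    intermediate D → side product (k = 0.370 min⁻¹)
    intermediate D → target (k = 0.0790 min⁻¹)
    starting material + protic impurity → quenched substrate (k = 100 M⁻¹ min⁻¹)
    target → over-reaction product (k = 3.20 × 10⁻⁴ min⁻¹)

At 5.00 h the flask held 1.43% of the charge as over-reaction product, which forms from target. From 4.0 min to 5.0 h the fade gives a fall of 1 percentage point, and the flask fell 1.3 points. A neighbour flask held protic impurity at 2.00% of the charge. For it the fade keeps the share at 16.3%, and 98.0% of the charge unquenched makes 16.0% target. That neighbour flask computed to a share of 16.3% and 15.8% target.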